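A direct plan would make ring C first and ring A last: an asymmetric hetero-Diels–Alder reaction of a protected 4-hydroxybenzaldehyde, then methylenation of the lactone, would give dienol ether A1. Double C-acylation of A1 with alkenylmalonyl dichloride A2 would build ring A (flavanone silyl ether A3, then desilylation).
Weakest would be (a) this annulation, unprecedented on such partners and run on two labile fragments at the point of convergence, with C- versus O-acylation and ketene formation left to chance;
(b) the four steps to A2 for a three-carbon unit, with alkene position and geometry resting on one kinetic protonation;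
(c) the methylenation to A1, an enol ether that can be neither purified nor stored, after a cycloaddition whose optical purity must be raised by crystallisation.

**Plan of the new route.** The retrosynthesis cuts C4–C4a (ring C, closed last), O1–C2 (Mitsunobu inversion of an (R)-carbinol from a catalytic ketone reduction), C6–C1' (aryllithium plus (S)-citronellal, then dehydration) and C8a–O1 (C–H borylation/oxidation). Rings A and B are bought as benzene rings; ring C is the only ring made. The feature used: on ring A the oxygens at C5 and C7 lie symmetrically about the axis O1–C8a···C6–C1'. With C4–C4a cut, the two carbons ortho to O1 (future C4a and C8) are exchanged by rotation about that axis, so ring closure can give only the 6-alkenyl isomer. No ring A annulation, no dienol ether and no malonyl chloride occur; the alkene comes from a stereoconvergent elimination, and C2 from catalyst control and one inversion.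

Key step: step 7

Remark: the facial sense of the transfer hydrogenation in step 5 is assumed to be that of simple aryl ketones; should it be reversed for this β-keto amide, the (S,S)-catalyst would be used.

Step 1
Reactants: 1 1,3-bis(methoxymethoxy)benzene; 2 (S)-citronellal
Product: 4 (3S)-1-[2,6-bis(methoxymethoxy)phenyl]-3,7-dimethyloct-6-en-1-ol (both C1 epimers), via aryllithium 3 (not isolated)
Conditions: n-BuLi, THF, 0 °C; 2, -78 °C to 0 °C; aq. NH4Cl
Reagents that add atoms: none
Why: Directed ortho-metalation puts lithium on the carbon between the two MOM ethers and the aryllithium adds 1,2 to the aldehyde; the carbinol centre may form as a mixture because step 2 removes it, and the non-enolisable C3 of citronellal is untouched.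

Step 2
Reactants: 4 (3S)-1-[2,6-bis(methoxymethoxy)phenyl]-3,7-dimethyloct-6-en-1-ol
Product: 6 2-[(1E,3S)-3,7-dimethylocta-1,6-dien-1-yl]-1,3-bis(methoxymethoxy)benzene, via sulfamate ester 5 (not isolated)
Conditions: Burgess reagent (MeO2CN-SO2NEt3 inner salt), toluene, rt to 50 °C
Reagents that add atoms: none
Why: In the Burgess dehydration the sulfamate ester eliminates by a syn (Ei) pathway without acid, only C2' carries β-hydrogens, and both carbinol epimers should converge on the E alkene because the transition state with aryl and alkyl anti is strongly preferred for a 2,6-disubstituted styrene.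

Step 3
Reactants: 6 2-[(1E,3S)-3,7-dimethylocta-1,6-dien-1-yl]-1,3-bis(methoxymethoxy)benzene
Product: 8 4-[(1E,3S)-3,7-dimethylocta-1,6-dien-1-yl]-3,5-bis(methoxymethoxy)phenol, via arylboronate 7 (not isolated)
Conditions: [Ir(OMe)(cod)]2 (cat.), 4,4'-di-tert-butyl-2,2'-bipyridine (cat.), B2pin2, methyl tert-butyl ether, 50 °C; then 30% H2O2, aq. NaOH, THF, 0 °C
Reagents that add atoms: hydrogen peroxide, OO
Why: Sterically controlled iridium-catalysed aromatic C–H borylation followed by oxidation of the C–B bond: in the 1,2,3-trisubstituted ring only the C–H para to the chain has no ortho substituent, and the two alkenes, each flanked by branching, should react more slowly than this arene C–H.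

Step 4
Reactants: 9 4-acetoxybenzoyl chloride; 10 Meldrum's acid (2,2-dimethyl-1,3-dioxane-4,6-dione)
Product: 12 3-(4-acetoxyphenyl)-N,N-dimethyl-3-oxopropanamide, via acyl Meldrum's acid 11 (not isolated)
Conditions: pyridine, CH2Cl2, 0 °C to rt; 1 M HCl wash, evaporate; Me2NH (2 M in THF, 1 equiv), toluene, sealed tube, 80 °C
Reagents that add atoms: dimethylamine, CNC
Why: C-Acylation of Meldrum's acid and thermal fragmentation to an acylketene that the amine traps is the standard β-keto amide synthesis; the amine is held as the salt of the acidic acyl Meldrum's acid until the ketene forms, which should protect the aryl acetate from aminolysis.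

Step 5
Reactants: 12 3-(4-acetoxyphenyl)-N,N-dimethyl-3-oxopropanamide
Product: 13 (R)-3-(4-acetoxyphenyl)-3-hydroxy-N,N-dimethylpropanamide
Conditions: RuCl[(R,R)-TsDPEN](p-cymene) (1 mol %), HCO2H/Et3N (5:2), EtOAc, rt
Reagents that add atoms: none
Why: In this Noyori–Ikariya asymmetric transfer hydrogenation of an aryl ketone the (R,R)-ligand should deliver hydride to the Si face (aryl group in the CH/π-stabilised position) and set the carbinol centre as R, while the acidic formate medium leaves aryl acetate and amide intact.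

Step 6
Reactants: 8 4-[(1E,3S)-3,7-dimethylocta-1,6-dien-1-yl]-3,5-bis(methoxymethoxy)phenol; 13 (R)-3-(4-acetoxyphenyl)-3-hydroxy-N,N-dimethylpropanamide
Product: 14 (S)-3-(4-acetoxyphenyl)-3-{4-[(1E,3S)-3,7-dimethylocta-1,6-dien-1-yl]-3,5-bis(methoxymethoxy)phenoxy}-N,N-dimethylpropanamide
Conditions: PPh3, DIAD (betaine preformed), toluene, 0 °C to rt
Reagents that add atoms: none
Why: In the Mitsunobu etherification the phenoxide displaces the oxyphosphonium group with inversion (SN2), turning the (R)-carbinol into the S-configured future C2; the electron-withdrawing acetate on ring B disfavours ionisation of the benzylic centre, which should hold back racemisation and elimination to the cinnamamide.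

Step 7
Reactants: 14 (S)-3-(4-acetoxyphenyl)-3-{4-[(1E,3S)-3,7-dimethylocta-1,6-dien-1-yl]-3,5-bis(methoxymethoxy)phenoxy}-N,N-dimethylpropanamide
Product: 17 (2S)-2-(4-acetoxyphenyl)-6-[(1E,3S)-3,7-dimethylocta-1,6-dien-1-yl]-5,7-bis(methoxymethoxy)chroman-4-one, via O-triflyl iminium triflate 15 (not isolated), via cyclic iminium triflate 16 (not isolated)
Conditions: (CF3SO2)2O (1.1 equiv), 2,6-di-tert-butyl-4-methylpyridine (2.5 equiv), CH2Cl2 (0.02 M), -78 to 0 °C; then NaOAc/AcOH buffer (pH 5), THF/H2O, rt to 40 °C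
Reagents that add atoms: water, O
Why: Electrophilic amide activation followed by intramolecular Friedel–Crafts acylation: triflic anhydride turns the tertiary amide into O-triflyl iminium 15, the trioxygenated ring attacks its carbon, triflate leaves and rearomatisation gives vinylogous amidinium 16, which the buffered water hydrolyses to the C4 ketone. The closest known reactions are the Vilsmeier–Haack acylation of phloroglucinol ethers by N,N-dimethylamides and the triflic-anhydride-mediated cyclisation of aryl-tethered tertiary amides to benzo-fused ketones. Ring C is the only ring closed, by forming C4–C4a in a 6-exo-trig attack of the arene on the iminium carbon. No stereocentre is formed, and C2 should keep the S configuration of step 6: no bond to it is touched, the hindered pyridine is too weak a base to turn 16 into an enamine (a 4-amino-2H-chromene that could ring-open), and the hydrolysis is run at pH 5. The step needs attack by the ring carbon ortho to O1 and not by the styrene: the position para to O1 is blocked by the chain, the two ortho carbons are equivalent by rotation about the O1–C8a···C6–C1' axis so that only the 6-alkenyl flavanone can form, and six-membered ring closure at high dilution should outrun intermolecular attack by the styrene β-carbon. The pyridine buffer keeps the medium free of strong acid, which neither the MOM ethers nor the styrene would survive.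

Step 8
Reactants: 17 (2S)-2-(4-acetoxyphenyl)-6-[(1E,3S)-3,7-dimethylocta-1,6-dien-1-yl]-5,7-bis(methoxymethoxy)chroman-4-one
Product: 20 (2S)-6-[(1E,3S)-3,7-dimethylocta-1,6-dien-1-yl]-5,7-dihydroxy-2-(4-hydroxyphenyl)chroman-4-one (CNP0150993.1), via bis(trimethylsilyl) ether 18 (not isolated), via 4'-acetate 19 (not isolated)
Conditions: Me3SiOTf, 2,2'-bipyridyl, MeCN, 0 °C to rt; then NH4OAc (excess), MeOH/H2O, rt
Reagents that add atoms: none
Why: Silyl transfer under non-protic, bipyridyl-buffered conditions converts the two aromatic MOM ethers into trimethylsilyl ethers (the methoxymethyl group is taken up by the bipyridyl), and neutral aqueous methanolic ammonium acetate then hydrolyses the silyl ethers and cleaves the aryl acetate; neither stage is basic enough for retro-oxa-Michael opening of ring C (C2 epimerisation, 6/8 scrambling) nor acidic enough to cyclise the o-hydroxystyrene chain.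

**Compound list**
1 | 1,3-bis(methoxymethoxy)benzene | COCOc1cccc(OCOC)c1 | starting material
2 | (S)-citronellal, (3S)-3,7-dimethyloct-6-enal | CC(C)=CCC[C@H](C)CC=O | starting material
3 | 2,6-bis(methoxymethoxy)phenyllithium (not isolated) | [Li]c1c(OCOC)cccc1OCOC | intermediate
4 | (3S)-1-[2,6-bis(methoxymethoxy)phenyl]-3,7-dimethyloct-6-en-1-ol, C1 undefined | CC(C)=CCC[C@H](C)CC(O)c1c(OCOC)cccc1OCOC | intermediate
5 | triethylammonium N-(methoxycarbonyl)sulfamate ester of 4 (not isolated) | CC(C)=CCC[C@H](C)CC(OS(=O)(=O)[N-]C(=O)OC)c1c(OCOC)cccc1OCOC.CC[NH+](CC)CC | intermediate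
6 | 2-[(1E,3S)-3,7-dimethylocta-1,6-dien-1-yl]-1,3-bis(methoxymethoxy)benzene | CC(C)=CCC[C@H](C)/C=C/c1c(OCOC)cccc1OCOC | intermediate
7 | 2-{4-[(1E,3S)-3,7-dimethylocta-1,6-dien-1-yl]-3,5-bis(methoxymethoxy)phenyl}-4,4,5,5-tetramethyl-1,3,2-dioxaborolane (not isolated) | CC(C)=CCC[C@H](C)/C=C/c1c(OCOC)cc(B2OC(C)(C)C(C)(C)O2)cc1OCOC | intermediate
8 | 4-[(1E,3S)-3,7-dimethylocta-1,6-dien-1-yl]-3,5-bis(methoxymethoxy)phenol | CC(C)=CCC[C@H](C)/C=C/c1c(OCOC)cc(O)cc1OCOC | intermediate
9 | 4-acetoxybenzoyl chloride | CC(=O)Oc1ccc(cc1)C(Cl)=O | starting material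
10 | Meldrum's acid, 2,2-dimethyl-1,3-dioxane-4,6-dione | CC1(C)OC(=O)CC(=O)O1 | starting material
11 | 5-[(4-acetoxyphenyl)(hydroxy)methylene]-2,2-dimethyl-1,3-dioxane-4,6-dione (not isolated) | CC(=O)Oc1ccc(cc1)C(O)=C1C(=O)OC(C)(C)OC1=O | intermediate
12 | 3-(4-acetoxyphenyl)-N,N-dimethyl-3-oxopropanamide | CC(=O)Oc1ccc(cc1)C(=O)CC(=O)N(C)C | intermediate
13 | (R)-3-(4-acetoxyphenyl)-3-hydroxy-N,N-dimethylpropanamide | CN(C)C(=O)C[C@H](c1ccc(OC(C)=O)cc1)O | intermediate
14 | (S)-3-(4-acetoxyphenyl)-3-{4-[(1E,3S)-3,7-dimethylocta-1,6-dien-1-yl]-3,5-bis(methoxymethoxy)phenoxy}-N,N-dimethylpropanamide | CC(C)=CCC[C@H](C)/C=C/c1c(OCOC)cc(O[C@@H](CC(=O)N(C)C)c2ccc(OC(C)=O)cc2)cc1OCOC | intermediate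
15 | O-triflyl iminium triflate of 14 (not isolated) | CC(C)=CCC[C@H](C)/C=C/c1c(OCOC)cc(O[C@@H](CC(OS(=O)(=O)C(F)(F)F)=[N+](C)C)c2ccc(OC(C)=O)cc2)cc1OCOC.[O-]S(=O)(=O)C(F)(F)F | intermediate
16 | (2S)-2-(4-acetoxyphenyl)-6-[(1E,3S)-3,7-dimethylocta-1,6-dien-1-yl]-5,7-bis(methoxymethoxy)-N,N-dimethylchroman-4-iminium triflate (not isolated) | CC(C)=CCC[C@H](C)/C=C/c1c(OCOC)cc2c(c1OCOC)C(=[N+](C)C)C[C@@H](c1ccc(OC(C)=O)cc1)O2.[O-]S(=O)(=O)C(F)(F)F | intermediate
17 | (2S)-2-(4-acetoxyphenyl)-6-[(1E,3S)-3,7-dimethylocta-1,6-dien-1-yl]-5,7-bis(methoxymethoxy)chroman-4-one | CC(C)=CCC[C@H](C)/C=C/c1c(OCOC)cc2c(c1OCOC)C(=O)C[C@@H](c1ccc(OC(C)=O)cc1)O2 | intermediate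
18 | (2S)-2-(4-acetoxyphenyl)-6-[(1E,3S)-3,7-dimethylocta-1,6-dien-1-yl]-5,7-bis(trimethylsilyloxy)chroman-4-one (not isolated) | CC(C)=CCC[C@H](C)/C=C/c1c(O[Si](C)(C)C)cc2c(c1O[Si](C)(C)C)C(=O)C[C@@H](c1ccc(OC(C)=O)cc1)O2 | intermediate
19 | (2S)-2-(4-acetoxyphenyl)-6-[(1E,3S)-3,7-dimethylocta-1,6-dien-1-yl]-5,7-dihydroxychroman-4-one (not isolated) | CC(C)=CCC[C@H](C)/C=C/c1c(O)cc2c(c1O)C(=O)C[C@@H](c1ccc(OC(C)=O)cc1)O2 | intermediate
20 | (2S)-6-[(1E,3S)-3,7-dimethylocta-1,6-dien-1-yl]-5,7-dihydroxy-2-(4-hydroxyphenyl)chroman-4-one, CNP0150993.1 | CC(C)=CCC[C@H](C)/C=C/c1c(O)cc2c(c1O)C(=O)C[C@@H](c1ccc(O)cc1)O2 | target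

Total step count: 8. Longest linear sequence: 6 (steps 1, 2, 3, 6, 7, 8).

**Steps most likely to fail**

Step 7. The activated amide may be consumed by the electron-rich styrene (acylation at C2' or cationic oligomerisation) before the ring closes, or the amidinium may resist hydrolysis. The fallback attaches the chain after ring C is closed; it sets out from 1, 2 and 13 and comes back at 17. Aryllithium 3 (from 1 as in step 1) would be quenched with 1,2-dibromotetrafluoroethane to give 2-bromo-1,3-bis(methoxymethoxy)benzene F1. Borylation–oxidation as in step 3 would give 4-bromo-3,5-bis(methoxymethoxy)phenol F2, and Mitsunobu reaction with 13 would give (S)-3-(4-acetoxyphenyl)-3-[4-bromo-3,5-bis(methoxymethoxy)phenoxy]-N,N-dimethylpropanamide F3. The ring closure of step 7, now on a substrate without any alkene, would give (2S)-2-(4-acetoxyphenyl)-6-bromo-5,7-bis(methoxymethoxy)chroman-4-one F4. Separately, 2 would be converted in one pot (C4F9SO2F, phosphazene base) into (S)-3,7-dimethyloct-6-en-1-yne F5, and pinacolborane with catalytic Cp2Zr(H)Cl would turn F5 into 2-[(1E,3S)-3,7-dimethylocta-1,6-dien-1-yl]-4,4,5,5-tetramethyl-1,3,2-dioxaborolane F6. Suzuki–Miyaura coupling of F4 with F6 (Pd(OAc)2, 2-dicyclohexylphosphino-2',6'-dimethoxybiphenyl, anhydrous K3PO4, toluene, 60 °C) would return to 17.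

Step 3. The styrene double bond may be borylated or hydroborated in competition with the arene C–H, or the diene may inhibit the catalyst. The fallback introduces the oxygen before the chain; it sets out from 1 and comes back at 8. Borylation–oxidation of 1 (no alkene present) would give 3,5-bis(methoxymethoxy)phenol F7, and iPr3SiCl/imidazole would give [3,5-bis(methoxymethoxy)phenoxy]triisopropylsilane F8. Lithiation with n-BuLi between the two MOM ethers (the bulky silyl ether shields its own ortho positions) and addition to 2 would give (3S)-1-[2,6-bis(methoxymethoxy)-4-(triisopropylsilyloxy)phenyl]-3,7-dimethyloct-6-en-1-ol F9. Burgess dehydration would give {4-[(1E,3S)-3,7-dimethylocta-1,6-dien-1-yl]-3,5-bis(methoxymethoxy)phenoxy}triisopropylsilane F10, and Bu4NF in THF would release 8.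

Step 6. The activated β-hydroxy amide may eliminate to the cinnamamide, or the benzylic centre may lose configuration by partial ionisation. The fallback forms the other C–O bond (C8a–O1), so that the benzylic carbon is never substituted; it sets out from 7 and 12 and comes back at 14. Boronate 7, isolated instead of oxidised, would be converted with KHF2 in MeOH/H2O into potassium {4-[(1E,3S)-3,7-dimethylocta-1,6-dien-1-yl]-3,5-bis(methoxymethoxy)phenyl}trifluoroborate F11. Ketone 12 would be reduced as in step 5 but with the (S,S)-catalyst to (S)-3-(4-acetoxyphenyl)-3-hydroxy-N,N-dimethylpropanamide F12. Chan–Lam etherification of F12 with F11 (Cu(OAc)2, 4-dimethylaminopyridine, 4 Å sieves, O2, CH2Cl2, rt) would give 14 with retention at carbon.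

**Further compounds**
F1 | step 7 | 2-bromo-1,3-bis(methoxymethoxy)benzene | COCOc1cccc(OCOC)c1Br
F2 | step 7 | 4-bromo-3,5-bis(methoxymethoxy)phenol | COCOc1cc(O)cc(OCOC)c1Br
F3 | step 7 | (S)-3-(4-acetoxyphenyl)-3-[4-bromo-3,5-bis(methoxymethoxy)phenoxy]-N,N-dimethylpropanamide | CN(C)C(=O)C[C@@H](c1ccc(OC(C)=O)cc1)Oc1cc(OCOC)c(Br)c(OCOC)c1
F4 | step 7 | (2S)-2-(4-acetoxyphenyl)-6-bromo-5,7-bis(methoxymethoxy)chroman-4-one | Brc1c(OCOC)cc2c(c1OCOC)C(=O)C[C@@H](c1ccc(OC(C)=O)cc1)O2
F5 | step 7 | (S)-3,7-dimethyloct-6-en-1-yne | CC(C)=CCC[C@H](C)C#C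
F6 | step 7 | 2-[(1E,3S)-3,7-dimethylocta-1,6-dien-1-yl]-4,4,5,5-tetramethyl-1,3,2-dioxaborolane | CC(C)=CCC[C@H](C)/C=C/B1OC(C)(C)C(C)(C)O1
F7 | step 3 | 3,5-bis(methoxymethoxy)phenol | COCOc1cc(O)cc(OCOC)c1
F8 | step 3 | [3,5-bis(methoxymethoxy)phenoxy]triisopropylsilane | COCOc1cc(O[Si](C(C)C)(C(C)C)C(C)C)cc(OCOC)c1
F9 | step 3 | (3S)-1-[2,6-bis(methoxymethoxy)-4-(triisopropylsilyloxy)phenyl]-3,7-dimethyloct-6-en-1-ol | CC(C)=CCC[C@H](C)CC(O)c1c(OCOC)cc(O[Si](C(C)C)(C(C)C)C(C)C)cc1OCOC
F10 | step 3 | {4-[(1E,3S)-3,7-dimethylocta-1,6-dien-1-yl]-3,5-bis(methoxymethoxy)phenoxy}triisopropylsilane | CC(C)=CCC[C@H](C)/C=C/c1c(OCOC)cc(O[Si](C(C)C)(C(C)C)C(C)C)cc1OCOC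
F11 | step 6 | potassium {4-[(1E,3S)-3,7-dimethylocta-1,6-dien-1-yl]-3,5-bis(methoxymethoxy)phenyl}trifluoroborate | CC(C)=CCC[C@H](C)/C=C/c1c(OCOC)cc([B-](F)(F)F)cc1OCOC.[K+]
F12 | step 6 | (S)-3-(4-acetoxyphenyl)-3-hydroxy-N,N-dimethylpropanamide | CN(C)C(=O)C[C@@H](c1ccc(OC(C)=O)cc1)O
A1 | direct plan | (S)-2-[4-(tert-butyldimethylsilyloxy)phenyl]-4-methoxy-6-methylene-3,6-dihydro-2H-pyran | C=C1C=C(OC)C[C@@H](c2ccc(O[Si](C)(C)C(C)(C)C)cc2)O1
A2 | direct plan | 2-[(1E,3S)-3,7-dimethylocta-1,6-dien-1-yl]malonyl dichloride | CC(C)=CCC[C@H](C)/C=C/C(C(=O)Cl)C(=O)Cl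
A3 | direct plan | (2S)-2-[4-(tert-butyldimethylsilyloxy)phenyl]-6-[(1E,3S)-3,7-dimethylocta-1,6-dien-1-yl]-5,7-dihydroxychroman-4-one | CC(C)=CCC[C@H](C)/C=C/c1c(O)cc2c(c1O)C(=O)C[C@@H](c1ccc(O[Si](C)(C)C(C)(C)C)cc1)O2
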